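The numbering is C1 lactone carbonyl, C2 its CH2, C3 CH–OO, C4 C(CH3)–O, C5 ring CH2, C6 C(CH3)–OO and C8 side-chain CH(CH3). The butanolide is cut from the 1,2-dioxane at C2–C3 and O–C4. One flask makes both bonds from a dihydrodioxin-3-yl diazomethyl ketone. Wolff rearrangement shifts C3 onto the diazo carbon with retention, water gives the acid, and iodine closes its carboxylate onto C4 of the ring alkene C4=C5. The step exploits the cis fusion of the lactone and dioxane rings across C3–C4. C3 and C6 arise together in a hydroxyl-directed singlet-oxygen (4+2) cycloaddition to an (E,E)-dienyl diol. Its carbinol carbon, from (R)-glyceraldehyde acetonide, becomes C1. C8 comes from (R)-citronellal.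

Key step: step 15

Assumption: singlet oxygen is taken to add to the diene face that carries the allylic hydroxyl in the conformer whose carbinol C–H eclipses C3=C4 beside the C4 methyl (least allylic 1,3-strain); this fixes (R)-glyceraldehyde acetonide as the enantiomer to buy.

Step 1
Reactants: 1 (4E)-5-phenylpent-4-en-1-ol
Product: 2 1-phenyl-5-{[(4E)-5-phenylpent-4-en-1-yl]sulfanyl}-1H-tetrazole
Conditions: 1-phenyl-1H-tetrazole-5-thiol, PPh3, DIAD, THF, 0 °C to rt
Reagents that add atoms: 1-phenyl-1H-tetrazole-5-thiol, Sc1nnnn1-c1ccccc1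
Why: Mitsunobu thioetherification of a primary alcohol by the acidic tetrazolethiol (SN2 on the alkoxyphosphonium salt); no stereocentre is involved.

Step 2
Reactants: 2 1-phenyl-5-{[(4E)-5-phenylpent-4-en-1-yl]sulfanyl}-1H-tetrazole
Product: 3 1-phenyl-5-{[(4E)-5-phenylpent-4-en-1-yl]sulfonyl}-1H-tetrazole
Conditions: (NH4)6Mo7O24·4H2O (cat.), 30% H2O2, EtOH, 0 °C to rt
Reagents that add atoms: hydrogen peroxide, OO
Why: Molybdate-catalysed sulfide-to-sulfone oxidation should be much faster than epoxidation of the styrene and gives the Julia–Kocienski partner.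

Step 3
Reactants: 4 (R)-citronellal
Product: 5 (4R)-4,8-dimethylnon-7-en-1-yne
Conditions: dimethyl (1-diazo-2-oxopropyl)phosphonate, K2CO3, MeOH, 0 °C to rt
Reagents that add atoms: dimethyl (1-diazo-2-oxopropyl)phosphonate, COP(=O)(OC)C(=[N+]=[N-])C(C)=O
Why: Ohira–Bestmann homologation turns the aldehyde into the terminal alkyne (future C5≡C6) under mild carbonate conditions that leave the bought β-stereocentre C8 untouched.

Step 4
Reactants: 5 (4R)-4,8-dimethylnon-7-en-1-yne
Product: 7 (4R)-4-methylhept-6-ynal, via ozonide 6 (not isolated)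
Conditions: O3, CH2Cl2, −78 °C (dye end point); then Me2S, −78 °C to rt
Reagents that add atoms: ozone, [O-][O+]=O
Why: Ozonolysis with reductive work-up; the electron-rich trisubstituted alkene reacts far faster than the terminal alkyne, so titration to the end point should cleave only the isopropylidene group.

Step 5
Reactants: 3 1-phenyl-5-{[(4E)-5-phenylpent-4-en-1-yl]sulfonyl}-1H-tetrazole; 7 (4R)-4-methylhept-6-ynal
Product: 9 [(1E,5E,9R)-9-methyldodeca-1,5-dien-11-yn-1-yl]benzene, via metalated sulfone 8 (not isolated)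
Conditions: KHMDS, DME, −60 °C; then 7, −60 °C to rt
Reagents that add atoms: none
Why: Julia–Kocienski olefination; the phenyltetrazolyl sulfone with a potassium counter-ion in a coordinating solvent should favour the anti adduct and hence the E-alkene C11=C12 after Smiles rearrangement and loss of SO2.

Step 6
Reactants: 9 [(1E,5E,9R)-9-methyldodeca-1,5-dien-11-yn-1-yl]benzene
Product: 11 [(1E,5E,9R,11E)-12-iodo-9,11-dimethyldodeca-1,5,11-trien-1-yl]benzene, via alkenylalane 10 (not isolated)
Conditions: Me3Al, Cp2ZrCl2 (0.25 equiv), CH2Cl2, 0 °C to rt; then I2, THF, −30 °C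
Reagents that add atoms: trimethylaluminium, C[Al](C)C; iodine, II
Why: Zirconium-catalysed carboalumination adds methyl and aluminium syn across the terminal alkyne with aluminium at the terminus, and iodinolysis with retention fixes the E geometry of C5=C6 (C7 trans to iodine); internal alkenes are inert.

Step 7
Reactants: 12 (R)-glyceraldehyde acetonide
Product: 13 (4S)-4-ethynyl-2,2-dimethyl-1,3-dioxolane
Conditions: dimethyl (1-diazo-2-oxopropyl)phosphonate, K2CO3, MeOH, 0 °C
Reagents that add atoms: dimethyl (1-diazo-2-oxopropyl)phosphonate, COP(=O)(OC)C(=[N+]=[N-])C(C)=O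
Why: Ohira–Bestmann homologation; the aldehyde is consumed quickly at low temperature, so the bought α-oxygenated stereocentre should be retained (its descriptor changes only through the priority rules).

Step 8
Reactants: 13 (4S)-4-ethynyl-2,2-dimethyl-1,3-dioxolane
Product: 15 (4S)-2,2-dimethyl-4-(prop-1-yn-1-yl)-1,3-dioxolane, via lithium acetylide 14 (not isolated)
Conditions: n-BuLi, THF, −78 °C; then MeI, −78 °C to rt
Reagents that add atoms: iodomethane, CI
Why: Deprotonation of the terminal alkyne and SN2 methylation bring in the C4 methyl group.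

Step 9
Reactants: 15 (4S)-2,2-dimethyl-4-(prop-1-yn-1-yl)-1,3-dioxolane
Product: 16 (4S)-2,2-dimethyl-4-[(1Z)-2-(4,4,5,5-tetramethyl-1,3,2-dioxaborolan-2-yl)prop-1-en-1-yl]-1,3-dioxolane
Conditions: pinacolborane, Cp2ZrHCl (10 mol %), Et3N (10 mol %), neat, 60 °C
Reagents that add atoms: pinacolborane, [H]B1OC(C)(C)C(C)(C)O1
Why: Zirconocene-hydride-catalysed syn hydroboration should place boron on the less hindered, methyl-bearing alkyne carbon (C4), which sets C3=C4 with boron trans to the dioxolane.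

Step 10
Reactants: 16 (4S)-2,2-dimethyl-4-[(1Z)-2-(4,4,5,5-tetramethyl-1,3,2-dioxaborolan-2-yl)prop-1-en-1-yl]-1,3-dioxolane
Product: 17 (2S,3Z)-4-(4,4,5,5-tetramethyl-1,3,2-dioxaborolan-2-yl)pent-3-ene-1,2-diol
Conditions: AcOH/H2O/THF, 40 °C
Reagents that add atoms: none
Why: Acid-catalysed acetal hydrolysis is done on the simple allylic system, before the acid-labile dienyl carbinol exists; the pinacol boronate should survive.

Step 11
Reactants: 11 [(1E,5E,9R,11E)-12-iodo-9,11-dimethyldodeca-1,5,11-trien-1-yl]benzene; 17 (2S,3Z)-4-(4,4,5,5-tetramethyl-1,3,2-dioxaborolan-2-yl)pent-3-ene-1,2-diol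
Product: 18 (2S,3E,5E,8R,11E,15E)-4,6,8-trimethyl-16-phenylhexadeca-3,5,11,15-tetraene-1,2-diol
Conditions: Pd(dppf)Cl2 (5 mol %), aq. K3PO4, THF, 40 °C, degassed
Reagents that add atoms: none
Why: Suzuki–Miyaura coupling of two alkenyl partners forms C4–C5 with retention on both sides and tolerates the free diol, giving the (3E,5E)-diene.

Step 12
Reactants: 18 (2S,3E,5E,8R,11E,15E)-4,6,8-trimethyl-16-phenylhexadeca-3,5,11,15-tetraene-1,2-diol
Product: 19 (1R)-1-{(3R,6R)-4,6-dimethyl-6-[(2R,5E,9E)-2-methyl-10-phenyldeca-5,9-dien-1-yl]-3,6-dihydro-1,2-dioxin-3-yl}ethane-1,2-diol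
Conditions: O2, tetraphenylporphyrin (1 mol %), hν (>500 nm), CH2Cl2, −30 °C
Reagents that add atoms: oxygen, O=O
Why: Singlet-oxygen (4+2) cycloaddition; suprafacial addition to the s-cis (E,E)-diene puts the two outer substituents (carbinol carbon on C3, C7 on C6) cis, hydrogen bonding of the incoming oxygen to the allylic hydroxyl in the conformer of least allylic 1,3-strain selects the face so that C3 and C6 are set together from the glyceraldehyde centre, and the isolated disubstituted alkenes are too unreactive to compete.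

Step 13
Reactants: 19 (1R)-1-{(3R,6R)-4,6-dimethyl-6-[(2R,5E,9E)-2-methyl-10-phenyldeca-5,9-dien-1-yl]-3,6-dihydro-1,2-dioxin-3-yl}ethane-1,2-diol
Product: 21 (3R,6R)-4,6-dimethyl-6-[(2R,5E,9E)-2-methyl-10-phenyldeca-5,9-dien-1-yl]-3,6-dihydro-1,2-dioxine-3-carboxylic acid, via dioxine aldehyde 20 (not isolated)
Conditions: NaIO4, THF/pH 7 buffer, 0 °C; extraction; then NaClO2, NaH2PO4, 2-methylbut-2-ene, t-BuOH/H2O, 0 °C
Reagents that add atoms: sodium chlorite, [Na+].[O-]Cl=O
Why: Periodate glycol cleavage followed by Pinnick oxidation in weakly acidic buffer turns the directing carbinol carbon into the carboxyl carbon without any base, so the base-labile CH–OO centre C3 should keep its configuration.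

Step 14
Reactants: 21 (3R,6R)-4,6-dimethyl-6-[(2R,5E,9E)-2-methyl-10-phenyldeca-5,9-dien-1-yl]-3,6-dihydro-1,2-dioxine-3-carboxylic acid
Product: 23 2-diazo-1-{(3R,6R)-4,6-dimethyl-6-[(2R,5E,9E)-2-methyl-10-phenyldeca-5,9-dien-1-yl]-3,6-dihydro-1,2-dioxin-3-yl}ethan-1-one, via acid chloride 22 (not isolated)
Conditions: 1-chloro-N,N,2-trimethylprop-1-en-1-amine, CH2Cl2, 0 °C; then CH2N2 (3 equiv), Et2O, −10 °C
Reagents that add atoms: diazomethane, C=[N+]=[N-]
Why: First half of an Arndt–Eistert homologation; the neutral chloroenamine makes the acid chloride without an amine base, and excess diazomethane is acylated and scavenges HCl, conditions chosen to avoid deprotonation at C3.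

Step 15
Reactants: 23 2-diazo-1-{(3R,6R)-4,6-dimethyl-6-[(2R,5E,9E)-2-methyl-10-phenyldeca-5,9-dien-1-yl]-3,6-dihydro-1,2-dioxin-3-yl}ethan-1-one
Product: 26 (3R,4S,4aR,7aS)-4-iodo-3,4a-dimethyl-3-[(2R,5E,9E)-2-methyl-10-phenyldeca-5,9-dien-1-yl]-4,4a,7,7a-tetrahydro-3H-furo[3,2-c][1,2]dioxin-6-one, via ketene 24 (not isolated), via dioxinylacetic acid 25 (not isolated)
Conditions: hν (365 nm LED), THF/H2O (9:1), 0 °C; then NaHCO3, I2, 0 °C, dark, same flask
Reagents that add atoms: water, O; iodine, II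
Why: Irradiation expels N2 from the s-Z diazoketone and C3 migrates from the carbonyl carbon to the diazo carbon (Wolff rearrangement, second half of an Arndt–Eistert homologation), so C2–C3 forms with retention at the migrating stereocentre, and water adds to ketene 24 to give acid 25. Without isolation, iodine forms iodonium ions reversibly, and only the one on the ring alkene C4=C5 that lies anti to the CH2CO2 arm is captured, the carboxylate oxygen attacking the tertiary terminus C4 (iodolactonisation, 5-exo-trig closure of the butanolide). C3 is thus controlled by the stereospecific 1,2-shift, C4 by the tether, which reaches only the ring face that carries C2 (cis fusion), and the temporary C5–I centre by anti addition. The step needs chemoselectivity for one of three alkenes and for the diazo chromophore: the two side-chain alkenes have no internal nucleophile, and 365 nm light is absorbed neither by the styrene nor by the O–O bond. Formation of the γ-lactone rather than the δ-lactone follows from Markovnikov opening at C4 and the smaller ring.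

Step 16
Reactants: 26 (3R,4S,4aR,7aS)-4-iodo-3,4a-dimethyl-3-[(2R,5E,9E)-2-methyl-10-phenyldeca-5,9-dien-1-yl]-4,4a,7,7a-tetrahydro-3H-furo[3,2-c][1,2]dioxin-6-one
Product: 27 CNP0365311.2
Conditions: Bu3SnH (1.2 equiv), Et3B (cat.), air, toluene, 0 °C
Reagents that add atoms: none
Why: Radical-chain deiodination at low temperature; the secondary C5 radical should be reduced faster than it can attack the ring O–O bond, whose endocyclic geometry denies the collinear alignment needed for homolytic substitution, and no stereocentre of the target is touched.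

Compound list
1 | (4E)-5-phenylpent-4-en-1-ol | OCCC/C=C/c1ccccc1 | starting material
2 | 1-phenyl-5-{[(4E)-5-phenylpent-4-en-1-yl]sulfanyl}-1H-tetrazole | C(CC/C=C/c1ccccc1)Sc1nnnn1-c1ccccc1 | intermediate
3 | 1-phenyl-5-{[(4E)-5-phenylpent-4-en-1-yl]sulfonyl}-1H-tetrazole | O=S(=O)(CCC/C=C/c1ccccc1)c1nnnn1-c1ccccc1 | intermediate
4 | (R)-citronellal, (3R)-3,7-dimethyloct-6-enal | C[C@H](CCC=C(C)C)CC=O | starting material
5 | (4R)-4,8-dimethylnon-7-en-1-yne | C[C@H](CCC=C(C)C)CC#C | intermediate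
6 | 3,3-dimethyl-5-[(3R)-3-methylhex-5-yn-1-yl]-1,2,4-trioxolane (ozonide, both epimers at the ring CH) | C[C@H](CCC1OOC(C)(C)O1)CC#C | intermediate
7 | (4R)-4-methylhept-6-ynal | C[C@H](CCC=O)CC#C | intermediate
8 | potassium salt of sulfone 3 (carbanion next to sulfur) | [K+].[CH-](CC/C=C/c1ccccc1)S(=O)(=O)c1nnnn1-c1ccccc1 | intermediate
9 | [(1E,5E,9R)-9-methyldodeca-1,5-dien-11-yn-1-yl]benzene | C[C@H](CC/C=C/CC/C=C/c1ccccc1)CC#C | intermediate
10 | dimethyl[(1E,4R,7E,11E)-2,4-dimethyl-12-phenyldodeca-1,7,11-trien-1-yl]alane | C[C@H](CC/C=C/CC/C=C/c1ccccc1)C/C(C)=C/[Al](C)C | intermediate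
11 | [(1E,5E,9R,11E)-12-iodo-9,11-dimethyldodeca-1,5,11-trien-1-yl]benzene | C[C@H](CC/C=C/CC/C=C/c1ccccc1)C/C(C)=C/I | intermediate
12 | (R)-glyceraldehyde acetonide, (4R)-2,2-dimethyl-1,3-dioxolane-4-carbaldehyde | O=C[C@H]1COC(C)(C)O1 | starting material
13 | (4S)-4-ethynyl-2,2-dimethyl-1,3-dioxolane | C#C[C@H]1COC(C)(C)O1 | intermediate
14 | lithium acetylide of 13 | [Li]C#C[C@H]1COC(C)(C)O1 | intermediate
15 | (4S)-2,2-dimethyl-4-(prop-1-yn-1-yl)-1,3-dioxolane | CC#C[C@H]1COC(C)(C)O1 | intermediate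
16 | (4S)-2,2-dimethyl-4-[(1Z)-2-(4,4,5,5-tetramethyl-1,3,2-dioxaborolan-2-yl)prop-1-en-1-yl]-1,3-dioxolane (boron trans to the dioxolane) | CC1(C)OB(OC1(C)C)/C(C)=C/[C@H]1COC(C)(C)O1 | intermediate
17 | (2S,3Z)-4-(4,4,5,5-tetramethyl-1,3,2-dioxaborolan-2-yl)pent-3-ene-1,2-diol | CC1(C)OB(OC1(C)C)/C(C)=C/[C@H](O)CO | intermediate
18 | (2S,3E,5E,8R,11E,15E)-4,6,8-trimethyl-16-phenylhexadeca-3,5,11,15-tetraene-1,2-diol | C[C@H](CC/C=C/CC/C=C/c1ccccc1)C/C(C)=C/C(C)=C/[C@H](O)CO | intermediate
19 | (1R)-1-{(3R,6R)-4,6-dimethyl-6-[(2R,5E,9E)-2-methyl-10-phenyldeca-5,9-dien-1-yl]-3,6-dihydro-1,2-dioxin-3-yl}ethane-1,2-diol (diol arm on C3 cis to the side chain on C6) | C[C@H](CC/C=C/CC/C=C/c1ccccc1)C[C@]1(C)C=C(C)[C@H]([C@H](O)CO)OO1 | intermediate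
20 | (3R,6R)-4,6-dimethyl-6-[(2R,5E,9E)-2-methyl-10-phenyldeca-5,9-dien-1-yl]-3,6-dihydro-1,2-dioxine-3-carbaldehyde | C[C@H](CC/C=C/CC/C=C/c1ccccc1)C[C@]1(C)C=C(C)[C@H](C=O)OO1 | intermediate
21 | (3R,6R)-4,6-dimethyl-6-[(2R,5E,9E)-2-methyl-10-phenyldeca-5,9-dien-1-yl]-3,6-dihydro-1,2-dioxine-3-carboxylic acid | C[C@H](CC/C=C/CC/C=C/c1ccccc1)C[C@]1(C)C=C(C)[C@H](C(=O)O)OO1 | intermediate
22 | acid chloride of 21 | C[C@H](CC/C=C/CC/C=C/c1ccccc1)C[C@]1(C)C=C(C)[C@H](C(=O)Cl)OO1 | intermediate
23 | 2-diazo-1-{(3R,6R)-4,6-dimethyl-6-[(2R,5E,9E)-2-methyl-10-phenyldeca-5,9-dien-1-yl]-3,6-dihydro-1,2-dioxin-3-yl}ethan-1-one | C[C@H](CC/C=C/CC/C=C/c1ccccc1)C[C@]1(C)C=C(C)[C@H](C(=O)C=[N+]=[N-])OO1 | intermediate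
24 | 2-{(3S,6R)-4,6-dimethyl-6-[(2R,5E,9E)-2-methyl-10-phenyldeca-5,9-dien-1-yl]-3,6-dihydro-1,2-dioxin-3-yl}ethen-1-one (ketene) | C[C@H](CC/C=C/CC/C=C/c1ccccc1)C[C@]1(C)C=C(C)[C@H](C=C=O)OO1 | intermediate
25 | 2-{(3S,6R)-4,6-dimethyl-6-[(2R,5E,9E)-2-methyl-10-phenyldeca-5,9-dien-1-yl]-3,6-dihydro-1,2-dioxin-3-yl}acetic acid | C[C@H](CC/C=C/CC/C=C/c1ccccc1)C[C@]1(C)C=C(C)[C@H](CC(=O)O)OO1 | intermediate
26 | (3R,4S,4aR,7aS)-4-iodo-3,4a-dimethyl-3-[(2R,5E,9E)-2-methyl-10-phenyldeca-5,9-dien-1-yl]-4,4a,7,7a-tetrahydro-3H-furo[3,2-c][1,2]dioxin-6-one (iodine on C5 trans to the lactone oxygen on C4) | C[C@H](CC/C=C/CC/C=C/c1ccccc1)C[C@]1(C)[C@@H](I)[C@]2(C)OC(=O)C[C@@H]2OO1 | intermediate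
27 | CNP0365311.2, (3R,4aS,7aS)-3,4a-dimethyl-3-[(2R,5E,9E)-2-methyl-10-phenyldeca-5,9-dien-1-yl]-4,4a,7,7a-tetrahydro-3H-furo[3,2-c][1,2]dioxin-6-one (3S,4S,6R,8R in the numbering of the overview) | C[C@H](CC/C=C/CC/C=C/c1ccccc1)C[C@]1(C)C[C@]2(C)OC(=O)C[C@@H]2OO1 | target

Total step count: 16.
Longest linear sequence: 10 steps (steps 3–6 and 11–16; the branches from 1 and from 12 are equally long).

Steps most likely to fail

1. Step 15 (key step).
- Risk: the photogenerated carbene may insert into water or attack the neighbouring peroxide oxygen instead of undergoing the 1,2-shift. Light may cleave the O–O bond. Photoproducts may consume iodine, so that the lactonisation stalls.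
- Fallback: this sets out from 23, uncouples the two events and avoids the free carbene. Wolff rearrangement catalysed by silver benzoate (PhCO2Ag) with ultrasound, in tert-butanol/THF in the dark, should give tert-butyl 2-{(3S,6R)-dihydrodioxin-3-yl}acetate F1, which is purified. CF3CO2H in CH2Cl2 at 0 °C frees acid 25, now isolated. I2/NaHCO3 in MeCN closes it to 26, where the route is rejoined.

2. Step 12.
- Risk: facial selectivity may be eroded because the primary hydroxyl, which sits on the opposite diene face, also binds the incoming singlet oxygen.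
- Fallback: this sets out from 18 and changes the substrate so that only one hydrogen-bond donor is left. TBSCl/imidazole should silylate the primary hydroxyl alone to give the tetraenol primary silyl ether F2. Photooxygenation of F2 in a non-polar solvent gives the dihydrodioxine silyl ether F3. HF·pyridine in THF returns to 19.

3. Step 11.
- Risk: transmetalation of the α-methyl-substituted alkenylboronate may be slow, with protodeboronation and loss of alkene geometry during a long reaction.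
- Fallback: the polarity of the coupling is reversed.
  - From 16, iododeboronation with N-iodosuccinimide in MeCN (retention) gives the iodopropenyl dioxolane F4.
  - Aqueous AcOH then gives the iodopentenediol F5.
  - From 11, Miyaura borylation (B2pin2, Pd(dppf)Cl2, KOAc, dioxane) gives the trienylboronate F6, with boron on the unhindered CH terminus.
  - Suzuki–Miyaura coupling of F5 and F6 comes back to 18.

Further compounds
F1 | step 15 | tert-butyl 2-{(3S,6R)-4,6-dimethyl-6-[(2R,5E,9E)-2-methyl-10-phenyldeca-5,9-dien-1-yl]-3,6-dihydro-1,2-dioxin-3-yl}acetate | C[C@H](CC/C=C/CC/C=C/c1ccccc1)C[C@]1(C)C=C(C)[C@H](CC(=O)OC(C)(C)C)OO1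
F2 | step 12 | (2S,3E,5E,8R,11E,15E)-1-[(tert-butyldimethylsilyl)oxy]-4,6,8-trimethyl-16-phenylhexadeca-3,5,11,15-tetraen-2-ol | C[C@H](CC/C=C/CC/C=C/c1ccccc1)C/C(C)=C/C(C)=C/[C@H](O)CO[Si](C)(C)C(C)(C)C
F3 | step 12 | (1R)-2-[(tert-butyldimethylsilyl)oxy]-1-{(3R,6R)-4,6-dimethyl-6-[(2R,5E,9E)-2-methyl-10-phenyldeca-5,9-dien-1-yl]-3,6-dihydro-1,2-dioxin-3-yl}ethan-1-ol | C[C@H](CC/C=C/CC/C=C/c1ccccc1)C[C@]1(C)C=C(C)[C@H]([C@H](O)CO[Si](C)(C)C(C)(C)C)OO1
F4 | step 11 | (4S)-4-[(1E)-2-iodoprop-1-en-1-yl]-2,2-dimethyl-1,3-dioxolane | I/C(C)=C/[C@H]1COC(C)(C)O1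
F5 | step 11 | (2S,3E)-4-iodopent-3-ene-1,2-diol | I/C(C)=C/[C@H](O)CO
F6 | step 11 | 2-[(1E,4R,7E,11E)-2,4-dimethyl-12-phenyldodeca-1,7,11-trien-1-yl]-4,4,5,5-tetramethyl-1,3,2-dioxaborolane | C[C@H](CC/C=C/CC/C=C/c1ccccc1)C/C(C)=C/B1OC(C)(C)C(C)(C)O1
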